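## Analysis of the target

CNP0358381.1 is a dearomatised acylphloroglucinol. Ring A is an enolised cyclohexane-1,3,5-trione, fused through C4a/C8a to a 2,2-dimethyl-2,3-dihydropyran-4-one (ring B). With chroman-4-one numbering, the C5 enol is hydrogen-bonded to the C4 carbonyl, C7 is a ketone and C8=C8a is a vinylogous ester. C6 is a quaternary stereocentre (R) that carries a prenyl group and a CH2 link to a cyclobutane; C8 carries an (R)-configured CH(n-Pr)CH2CO2H chain. The cyclobutane is 1,2-trans: C1' (S) bears the link, C2' (R) an isopropenyl group, C3' is the gem-dimethyl carbon and C4' a CH2. The four stereocentres form three units (C1'/C2', C6, the side-chain carbon) separated by CH2 or sp2 atoms, so none can be relayed from another and each needs its own source of asymmetry. Sensitive features are the two alkenes (ozone, strong acid, electrophilic halogen), the cyclobutylcarbinyl positions (ring expansion once cationic), the oxidisable, O/C-ambident trione, a chromanone that can open by retro-oxa-Michael reaction, and an acid that can lactonise onto a neighbouring oxygen. The hard parts are a cyclobutane with three contiguous substituted carbons, one of them quaternary, the placement of the ring B oxygen next to C8 and not next to C6, and the isolated quaternary centre C6. The strategy rests on the C2'–C3' bond: a nitrogen inserted between the isopropenyl-bearing carbon and the gem-dimethyl carbon turns the four-membered ring into a 2,3-trans-5,5-dimethylpyrrolidine whose ring carbons and exocyclic carbon are those of pyroglutamic acid (1), C2 of 1 becoming C2'.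

## Retrosynthetic reasoning

38 from 37: only the carboxyl group changes. The acid is carried as a methyl ester, because a free acid would lactonise onto O7 at the aromatic stage and would compete as a nucleophile in the allylation.

37 from 35 and 36: the C6–prenyl bond is cut. In aromatic 35, C6 is the only ring carbon between two free oxygens (O5, O7), so with every other position filled it is where a dearomatising alkylation must occur. Making the quaternary centre last means it is created at the reacting carbon under a chiral palladium catalyst and sees no further C–C bond formation. Cutting the C6–CH2(cyclobutyl) bond here instead would require substitution at a β-branched primary carbon. The forward reaction must achieve C- over O-allylation, attack at the unsubstituted allyl terminus, and one face of the ring.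

35 from 34: the ester and the O7 phenol are closed to a lactone. The lactone masks both groups during the cross-coupling.

34 from 31 and 23: the aryl C6–CH2 bond is cut, as an sp2–sp3 coupling between the C6 iodide of 31 and zinc reagent 33 (from 23 through 32). An electrophilic alkylation of the chromanone would not tell C6 from C8; the iodine atom carries that information. This is the convergent point, joining two halves of similar size.

31 from 29 and 30: the C8–side-chain bond and the O7–acyl bond are cut together. A carbene-catalysed oxidative annulation with 30 sets the (R) side-chain centre; with C6 blocked by iodine, only C8 can react.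

29 from 26 (through 27 and 28): the C6–I bond. A silyl ether on O7 leaves the hydrogen-bonded 5-OH as the only free phenol, and halogenation goes ortho to it.

26 from 24 and 25: ring B is built on threefold-symmetric 24, so the position of its oxygen is unambiguous. If ring B were closed after C6 and C8 are substituted, the acyl group would have two different neighbouring oxygens to choose from.

23 from 18 (through 20, 21, 22): functional-group changes only. The isopropenyl group comes from the tertiary carbinol by elimination; the iodomethyl group comes from the vinyl group by excision of its terminal carbon. The vinyl group is cleaved while the carbinol is still masked, because an isopropenyl group would not survive ozonolysis.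

18 from 16 (key disconnection): the ring bond between the carbinol-bearing carbon and the gem-dimethyl carbon is replaced by C–N–C. It is the only cyclobutane bond whose two ends map onto the α-carbon and the (gem-dimethylated) carbonyl carbon of an amino acid lactam. This gains the ring and relays the C2' configuration from the chiral pool. The forward step must aminate a hindered nitrogen, lose nitrogen, and close the biradical faster than it fragments, trans to the vinyl group.

16 from 12 (through 13 and 14): the two methyl groups on C5 replace the lactam carbonyl oxygen. Reagent 3 opens the ring to methyl ketone 13, which recloses to imine 14, and 15 adds to the imine.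

12 from 9 and 10: the C3–vinyl bond, by conjugate addition anti to the bulky C2 substituent.

9 from 1 (through 2, 4, 5, 6) and 3: dehydrogenation of the protected lactam, and the carbinol from the ester with 3. The carbinol is made at the outset because an ester at C2 would racemise in the unsaturated lactam and would not survive the later organometallic steps.

## Alternatives that were turned down

Alternative 1: Ring A is taken from the symmetric 2,2-dialkylated trione A2, in which C6 is not yet a stereocentre; the C8–side-chain and O7–acyl bonds are the disconnection. Forward, a chiral triazolylidene carbene and an oxidant turn enal 30 into an unsaturated acyl azolium, one ring CH2 of A2 adds to its β-carbon and the adjacent enol oxygen is acylated, giving enol lactone A1 with C6 and the side-chain centre set together.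
- For: it is the most convergent endgame. The symmetry of A2 removes the C6/C8 question that costs the chosen route an iodination and a cross-coupling, and on step count after the cyclobutane it is clearly stronger.
- Against: the catalyst reads the face of the enoyl unit, but which CH2 reacts, and so the configuration at C6, depends only on how differently a prenyl and a cyclobutylmethyl group shield the two faces of the flat trione. A1 still lacks the acyl group, which must then cyclise onto the oxygen next to C8 and not onto the equally available one next to C6. A2 needs the enantiopure cyclobutane anyway.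
- Comparison: the chosen route uses the same carbene manifold (step 19), but on an aromatic nucleus with one free carbon, where only the side-chain centre is at stake. It sets C6 separately at the reacting carbon and fixes ring B on symmetric 24, at the price of more steps.

Alternative 2: The cyclobutane is cut at C1'–C4' and traced to a five-membered carbocycle, α-diazoketone A4. Forward, photolysis in an alcohol (Wolff rearrangement) moves the ring CH2 from the carbonyl carbon to the diazo carbon with extrusion of nitrogen; the ketene is trapped as ester A3 and base equilibration gives the trans isomer.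
- For: the migration does not pass through a biradical that can fragment, so the ring-forming step is more reliable than step 10. A3 already carries the isopropenyl group and a carboxyl carbon for the link, so steps 11–14 would shrink to a reduction and an iodination. On both points this alternative is stronger.
- Against: the asymmetry must come from a catalytic step on an achiral cyclopentenone. The diazo group must sit on the more hindered α-carbon, next to the stereocentre; diazo transfer through α-formylation prefers the open α'-CH2, which would lead to a 1,3-disubstituted cyclobutane. The isopropenyl group also sits beside a carbene centre during photolysis.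
- Comparison: the chosen route takes both cyclobutane stereocentres from a cheap amino acid by a substrate-controlled cuprate addition, and there is no question of where the extruded atom sits.

Alternative 3: Ring A is opened at C4a–C5. The acyclic keto thioester A6 (thiol part taken as ethyl) already contains ring B as a dihydropyranone and the quaternary carbon between a ketone and the thioester. Forward, a strong amide base forms the extended enolate of the dihydropyranone, whose α-carbon attacks the thioester (Claisen condensation) to give tert-butyl ester A5.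
- For: ring B exists before ring A, so the position of its oxygen is beyond doubt, which is cleaner than steps 16–20; no dearomatisation with its O/C and facial selectivity is needed. On these points it is the stronger plan.
- Against: the configuration at C6 must be built into A6 as an acyclic quaternary carbon whose two acyl arms differ only as ketone and thioester. That unit is a non-enolisable 1,3-dicarbonyl, open to retro-Claisen cleavage under the ring-closing conditions. The tert-butyl ester must finally be removed by acid in the presence of a prenyl group beside an enol and of the isopropenylcyclobutane. The plan is silent on the cyclobutane.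
- Comparison: the chosen route creates C6 last and catalytically from flat 35, and ends with a basic ester cleavage that leaves the alkenes alone.

Key step: step 10

Remark on the chemistry: the target is treated as the tautomer drawn (C5 enol, C7 ketone). Ring A/B atoms are numbered as in chroman-4-one and the cyclobutane as C1' (link), C2' (isopropenyl), C3' (CMe2), C4'. TBS = tert-butyldimethylsilyl, Boc = tert-butoxycarbonyl.

## Route

Step 1
Reactants: 1 D-pyroglutamic acid [(R)-5-oxopyrrolidine-2-carboxylic acid]
Product: 2 methyl (R)-5-oxopyrrolidine-2-carboxylate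
Conditions: SOCl2, MeOH, −10 °C → rt
Reagents that add atoms: methanol, CO
Why: Acid-catalysed esterification with HCl generated in situ; the stereocentre is not involved and the cold, short treatment avoids methanolysis of the lactam.

Step 2
Reactants: 2 methyl (R)-5-oxopyrrolidine-2-carboxylate; 3 methylmagnesium bromide
Product: 4 (R)-5-(2-hydroxypropan-2-yl)pyrrolidin-2-one
Conditions: MeMgBr (3.5 equiv), THF, 0 °C → rt; aq. NH4Cl
Reagents that add atoms: none
Why: Double Grignard addition to the ester; the first equivalent deprotonates the lactam N–H, and the resulting anion protects the ring carbonyl, so only the ester becomes the tertiary carbinol and C2 is not epimerised.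

Step 3
Reactants: 4 (R)-5-(2-hydroxypropan-2-yl)pyrrolidin-2-one
Product: 5 (R)-5-[2-(TBSO)propan-2-yl]pyrrolidin-2-one
Conditions: TBSOTf, 2,6-lutidine, CH2Cl2, 0 °C → rt
Reagents that add atoms: tert-butyldimethylsilyl trifluoromethanesulfonate, CC(C)(C)[Si](C)(C)OS(=O)(=O)C(F)(F)F
Why: Silylation of a hindered tertiary alcohol with the silyl triflate; the ether prevents alkoxide attack on the later N-acyl group and keeps a free 1,2-amino alcohol away from the iodine oxidant of step 10.

Step 4
Reactants: 5 (R)-5-[2-(TBSO)propan-2-yl]pyrrolidin-2-one
Product: 6 tert-butyl (R)-2-[2-(TBSO)propan-2-yl]-5-oxopyrrolidine-1-carboxylate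
Conditions: Boc2O, DMAP (cat.), Et3N, MeCN, rt
Reagents that add atoms: di-tert-butyl dicarbonate, CC(C)(C)OC(=O)OC(=O)OC(C)(C)C
Why: N-Acylation of the lactam; the imide-type nitrogen makes the ring enolisable, a good conjugate acceptor, and openable by a Grignard reagent.

Step 5
Reactants: 6 tert-butyl (R)-2-[2-(TBSO)propan-2-yl]-5-oxopyrrolidine-1-carboxylate
Product: 9 tert-butyl (R)-2-[2-(TBSO)propan-2-yl]-5-oxo-2,5-dihydro-1H-pyrrole-1-carboxylate, via α-phenylselanyl lactam 7 (not isolated), via selenoxide 8 (not isolated)
Conditions: LiN(SiMe3)2, THF, −78 °C; PhSeCl; then H2O2 (30 %), pyridine, CH2Cl2, 0 °C → rt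
Reagents that add atoms: none
Why: α-Selenenylation of the lactam enolate followed by selenoxide syn-elimination, which can only form the C3=C4 double bond; the buffered oxidation avoids γ-deprotonation at C2.

Step 6
Reactants: 9 tert-butyl (R)-2-[2-(TBSO)propan-2-yl]-5-oxo-2,5-dihydro-1H-pyrrole-1-carboxylate; 10 vinylmagnesium bromide
Product: 12 tert-butyl (2R,3S)-2-[2-(TBSO)propan-2-yl]-3-ethenyl-5-oxopyrrolidine-1-carboxylate, via silyl ketene aminal 11 (not isolated)
Conditions: CH2=CHMgBr (2.5 equiv), CuBr·SMe2 (1.25 equiv), Me3SiCl, THF, −78 → −40 °C; aq. NH4Cl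
Reagents that add atoms: none
Why: Conjugate addition of a magnesium divinylcuprate (monovalent copper) to the N-acyl unsaturated lactam; the vinyl group enters C3 anti to the bulky C2 substituent (1,2-induction), which sets the 2,3-trans relationship.

Step 7
Reactants: 12 tert-butyl (2R,3S)-2-[2-(TBSO)propan-2-yl]-3-ethenyl-5-oxopyrrolidine-1-carboxylate; 3 methylmagnesium bromide
Product: 13 tert-butyl N-[(3R,4S)-2-(TBSO)-4-ethenyl-2-methyl-6-oxoheptan-3-yl]carbamate
Conditions: MeMgBr (1.3 equiv), THF, −78 °C; aq. NH4Cl
Reagents that add atoms: none
Why: Grignard addition to the ring carbonyl of an N-Boc lactam opens the ring to the N-Boc amino methyl ketone; the carbamate carbonyl is less electrophilic and the tetrahedral adduct persists in the cold, which limits over-addition.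

Step 8
Reactants: 13 tert-butyl N-[(3R,4S)-2-(TBSO)-4-ethenyl-2-methyl-6-oxoheptan-3-yl]carbamate
Product: 14 (2R,3S)-2-[2-(TBSO)propan-2-yl]-3-ethenyl-5-methyl-3,4-dihydro-2H-pyrrole
Conditions: CF3CO2H, CH2Cl2, 0 °C; then aq. K2CO3
Reagents that add atoms: none
Why: Acidolysis of the carbamate; the freed amine condenses with the ketone to the five-membered cyclic ketimine, and the tertiary silyl ether should survive brief anhydrous acid.

Step 9
Reactants: 14 (2R,3S)-2-[2-(TBSO)propan-2-yl]-3-ethenyl-5-methyl-3,4-dihydro-2H-pyrrole; 15 methyllithium
Product: 16 (2R,3S)-2-[2-(TBSO)propan-2-yl]-3-ethenyl-5,5-dimethylpyrrolidine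
Conditions: MeLi, CeCl3, THF, −78 → −20 °C
Reagents that add atoms: none
Why: 1,2-Addition of the weakly basic organocerium reagent (trivalent cerium) to an enolisable ketimine; the new carbon bears two methyl groups, so no stereocentre arises.

Step 10
Reactants: 16 (2R,3S)-2-[2-(TBSO)propan-2-yl]-3-ethenyl-5,5-dimethylpyrrolidine
Product: 18 tert-butyl({2-[(1S,2S)-2-ethenyl-4,4-dimethylcyclobutyl]propan-2-yl}oxy)dimethylsilane, via 1,1-diazene 17 (not isolated)
Conditions: PhI(OH)OTs (2.5 equiv), NH2CO2NH4 (8 equiv), CF3CH2OH, 80 °C
Reagents that add atoms: none
Why: PhI(OH)OTs and ammonia from the carbamate form an iodonitrene that aminates N1; further oxidation gives 1,1-diazene 17, which loses nitrogen to a singlet 1,4-biradical (C2 and C5) that recombines to the C2–C5 bond. The closest known reaction type is the iodonitrene-mediated nitrogen deletion of pyrrolidines to cyclobutanes, which is stereoretentive; a substrate whose radical centres carry neither aryl nor ester groups lies at the margin of what is documented. The four-membered ring closes by radical–radical recombination, a formal contraction of the five-membered ring by extrusion of N1. The stereocentre re-formed at the carbinol-bearing carbon is controlled by C3, which is never a radical: closure faster than bond rotation retains the trans arrangement, and a rotated radical would still close anti to the vinyl group because of the bulky silyloxypropyl substituent, so both paths give the (1S,2S) isomer. The step needs recombination to beat β-scission of the C3–C4 bond into two alkenes; unstabilised radical centres (the isopropenyl group is carried as the saturated carbinol, so no allyl radical forms) and the substituents that hold the radical ends close should favour closure. It also needs N-amination to beat oxidation of the amine or the vinyl group by trivalent iodine: C5 has no hydrogen, the silyl ether blocks the cleavage open to a free 1,2-amino alcohol, and the excess ammonia source keeps the free oxidant concentration low.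

Step 11
Reactants: 18 tert-butyl({2-[(1S,2S)-2-ethenyl-4,4-dimethylcyclobutyl]propan-2-yl}oxy)dimethylsilane
Product: 20 {(1R,2S)-2-[2-(TBSO)propan-2-yl]-3,3-dimethylcyclobutyl}methanol, via aldehyde 19 (not isolated)
Conditions: O3, CH2Cl2/MeOH, −78 °C; then NaBH4, −78 °C → rt
Reagents that add atoms: ozone, [O-][O+]=O
Why: Ozonolysis of the only alkene with reductive work-up directly to the alcohol, so the epimerisable aldehyde is never handled; the ring stereocentres are not touched.

Step 12
Reactants: 20 {(1R,2S)-2-[2-(TBSO)propan-2-yl]-3,3-dimethylcyclobutyl}methanol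
Product: 21 2-[(1S,2R)-2-(hydroxymethyl)-4,4-dimethylcyclobutyl]propan-2-ol
Conditions: Bu4NF, THF, 60 °C
Reagents that add atoms: none
Why: Fluoride cleavage of the tertiary silyl ether, which needs warming; no acid is used, so the carbinol beside the four-membered ring is not ionised.

Step 13
Reactants: 21 2-[(1S,2R)-2-(hydroxymethyl)-4,4-dimethylcyclobutyl]propan-2-ol
Product: 22 2-[(1S,2R)-2-(iodomethyl)-4,4-dimethylcyclobutyl]propan-2-ol
Conditions: PPh3, I2, imidazole, CH2Cl2, 0 °C → rt
Reagents that add atoms: iodine, II
Why: Appel reaction; only the primary alcohol forms the alkoxyphosphonium ion at a useful rate, and the trans arrangement keeps the tertiary hydroxyl from closing a strained trans-fused oxolane onto it.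

Step 14
Reactants: 22 2-[(1S,2R)-2-(iodomethyl)-4,4-dimethylcyclobutyl]propan-2-ol
Product: 23 (2R,3R)-3-(iodomethyl)-1,1-dimethyl-2-(prop-1-en-2-yl)cyclobutane
Conditions: SOCl2, pyridine, 0 °C
Reagents that add atoms: none
Why: E2-type elimination of the chlorosulfite in pyridine; six methyl hydrogens against one shielded ring hydrogen, and the strain of an alkylidenecyclobutane, favour the isopropenyl group. The basic medium is chosen to avoid a free cyclobutylcarbinyl cation.

Step 15
Reactants: 24 phloroglucinol; 25 3-methylbut-2-enoic acid
Product: 26 5,7-dihydroxy-2,2-dimethylchroman-4-one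
Conditions: P2O5, MeSO3H, 70 °C
Reagents that add atoms: none
Why: Friedel–Crafts acylation followed by intramolecular oxa-Michael addition; on threefold-symmetric 24 only one chromanone can form, which settles the position of the ring B oxygen.

Step 16
Reactants: 26 5,7-dihydroxy-2,2-dimethylchroman-4-one
Product: 27 7-(TBSO)-5-hydroxy-2,2-dimethylchroman-4-one
Conditions: TBSCl, imidazole, DMF, 0 °C
Reagents that add atoms: tert-butyldimethylsilyl chloride, CC(C)(C)[Si](C)(C)Cl
Why: The 5-OH is locked in a hydrogen bond to the C4 carbonyl, so only the more acidic, free 7-OH is silylated.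

Step 17
Reactants: 27 7-(TBSO)-5-hydroxy-2,2-dimethylchroman-4-one
Product: 28 7-(TBSO)-5-hydroxy-6-iodo-2,2-dimethylchroman-4-one
Conditions: N-iodosuccinimide, DMF, 0 °C → rt
Reagents that add atoms: N-iodosuccinimide, O=C1CCC(=O)N1I
Why: Electrophilic aromatic iodination; 5,7-dioxygenated chromones and chromanones with a free chelated 5-OH and an etherified O7 are known to be halogenated ortho to the phenol, at C6. The constitution is to be confirmed by HMBC before the material is carried on.

Step 18
Reactants: 28 7-(TBSO)-5-hydroxy-6-iodo-2,2-dimethylchroman-4-one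
Product: 29 5,7-dihydroxy-6-iodo-2,2-dimethylchroman-4-one
Conditions: Bu4NF, AcOH, THF, 0 °C
Reagents that add atoms: none
Why: Buffered fluoride cleavage of an aryl silyl ether, which is labile because the phenol is acidic; the iodide and the chromanone are untouched.

Step 19
Reactants: 29 5,7-dihydroxy-6-iodo-2,2-dimethylchroman-4-one; 30 (E)-hex-2-enal
Product: 31 lactone between O7 and the carboxyl group of (R)-3-(5,7-dihydroxy-6-iodo-2,2-dimethyl-4-oxochroman-8-yl)hexanoic acid
Conditions: chiral aminoindanol-derived N-mesityl triazolium chloride (10 mol %), 3,3',5,5'-tetra-tert-butyldiphenoquinone (1.2 equiv), DBU, toluene, rt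
Reagents that add atoms: none
Why: Oxidative N-heterocyclic carbene catalysis, a formal [3+3] annulation known for naphthols and stable enols: the enal becomes an α,β-unsaturated acyl azolium, the phenoxide adds through C8 (the only free ring carbon) to its β-carbon, and O7 is acylated with release of the carbene. The catalyst antipode is chosen so that C8 adds to the Re face of the β-carbon, which gives the (R) centre.

Step 20
Reactants: 23 (2R,3R)-3-(iodomethyl)-1,1-dimethyl-2-(prop-1-en-2-yl)cyclobutane; 31 iodo lactone
Product: 34 lactone between O7 and the carboxyl group of (R)-3-[5,7-dihydroxy-2,2-dimethyl-6-{[(1S,2R)-3,3-dimethyl-2-(prop-1-en-2-yl)cyclobutyl]methyl}-4-oxochroman-8-yl]hexanoic acid, via alkyllithium 32 (not isolated), via alkylzinc chloride 33 (not isolated)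
Conditions: 23, t-BuLi (2.1 equiv), Et2O, −78 °C; ZnCl2, THF, −78 °C → rt; then 31, Pd(OAc)2 (5 mol %), SPhos (10 mol %), THF/NMP, 40 °C
Reagents that add atoms: none
Why: Negishi coupling (sp3–sp2); iodine–lithium exchange and transmetalation to zinc are polar steps at low temperature that should leave the cyclobutylcarbinyl unit and both stereocentres intact. The zinc reagent tolerates lactone, ketone and the hydrogen-bonded phenol.

Step 21
Reactants: 34 coupled lactone
Product: 35 methyl (R)-3-[5,7-dihydroxy-2,2-dimethyl-6-{[(1S,2R)-3,3-dimethyl-2-(prop-1-en-2-yl)cyclobutyl]methyl}-4-oxochroman-8-yl]hexanoate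
Conditions: NaOMe, MeOH, 0 °C; then AcOH; used without delay
Reagents that add atoms: methanol, CO
Why: Transesterification of the aryl ester frees O7, so that C6 lies between two phenolic oxygens, and stores the acid as its methyl ester.

Step 22
Reactants: 35 methyl ester; 36 3-methylbut-2-en-1-yl acetate (prenyl acetate)
Product: 37 methyl (R)-3-[(6R)-5-hydroxy-2,2-dimethyl-6-{[(1S,2R)-3,3-dimethyl-2-(prop-1-en-2-yl)cyclobutyl]methyl}-6-(3-methylbut-2-en-1-yl)-4,7-dioxo-3,4,6,7-tetrahydro-2H-chromen-8-yl]hexanoate
Conditions: Pd2(dba)3·CHCl3 (2.5 mol %), trans-N,N'-(cyclohexane-1,2-diyl)bis[2-(diphenylphosphanyl)benzamide] (7.5 mol %), Cs2CO3, THF, 0 °C → rt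
Reagents that add atoms: none
Why: Dearomatising Tsuji–Trost allylation run as an asymmetric allylic alkylation (zerovalent palladium): the phenoxide attacks the unsubstituted terminus of the 1,1-dimethylallyl palladium complex through C6, the only carbon between two oxygens. O-Prenyl ethers re-ionise under the catalyst, so the C-alkylated trione is the sink. The chiral ligand selects the face at C6; the (6R) isomer is wanted, the ligand antipode that gives it is assigned in the first run, and the remote stereocentres are expected to exert little bias.

Step 23
Reactants: 37 methyl ester of the target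
Product: 38 CNP0358381.1, (R)-3-[(6R)-5-hydroxy-2,2-dimethyl-6-{[(1S,2R)-3,3-dimethyl-2-(prop-1-en-2-yl)cyclobutyl]methyl}-6-(3-methylbut-2-en-1-yl)-4,7-dioxo-3,4,6,7-tetrahydro-2H-chromen-8-yl]hexanoic acid
Conditions: LiOH, THF/H2O, 0 °C → rt; then 1 M HCl to pH 3
Reagents that add atoms: lithium hydroxide, [Li+].[OH-]
Why: Saponification; under these conditions the enolised trione is present as its unreactive enolate, no stereocentre is acidic, and the acid is released on mild acidification.

## Compound list

1 | D-pyroglutamic acid, (R)-5-oxopyrrolidine-2-carboxylic acid | OC(=O)[C@H]1CCC(=O)N1 | starting material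
2 | methyl (R)-5-oxopyrrolidine-2-carboxylate | COC(=O)[C@H]1CCC(=O)N1 | intermediate
3 | methylmagnesium bromide | C[Mg]Br | starting material
4 | (R)-5-(2-hydroxypropan-2-yl)pyrrolidin-2-one | CC(C)(O)[C@H]1CCC(=O)N1 | intermediate
5 | (R)-5-[2-(TBSO)propan-2-yl]pyrrolidin-2-one | CC(C)(O[Si](C)(C)C(C)(C)C)[C@H]1CCC(=O)N1 | intermediate
6 | tert-butyl (R)-2-[2-(TBSO)propan-2-yl]-5-oxopyrrolidine-1-carboxylate | CC(C)(O[Si](C)(C)C(C)(C)C)[C@H]1CCC(=O)N1C(=O)OC(C)(C)C | intermediate
7 | tert-butyl (2R)-2-[2-(TBSO)propan-2-yl]-5-oxo-4-(phenylselanyl)pyrrolidine-1-carboxylate (both C4 epimers) | CC(C)(O[Si](C)(C)C(C)(C)C)[C@H]1CC([Se]c2ccccc2)C(=O)N1C(=O)OC(C)(C)C | intermediate (not isolated)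
8 | tert-butyl (2R)-4-(benzeneseleninyl)-2-[2-(TBSO)propan-2-yl]-5-oxopyrrolidine-1-carboxylate | CC(C)(O[Si](C)(C)C(C)(C)C)[C@H]1CC([Se](=O)c2ccccc2)C(=O)N1C(=O)OC(C)(C)C | intermediate (not isolated)
9 | tert-butyl (R)-2-[2-(TBSO)propan-2-yl]-5-oxo-2,5-dihydro-1H-pyrrole-1-carboxylate | CC(C)(O[Si](C)(C)C(C)(C)C)[C@H]1C=CC(=O)N1C(=O)OC(C)(C)C | intermediate
10 | vinylmagnesium bromide | C=C[Mg]Br | starting material
11 | tert-butyl (2R,3R)-2-[2-(TBSO)propan-2-yl]-3-ethenyl-5-[(trimethylsilyl)oxy]-2,3-dihydro-1H-pyrrole-1-carboxylate | CC(C)(O[Si](C)(C)C(C)(C)C)[C@H]1[C@H](C=C)C=C(O[Si](C)(C)C)N1C(=O)OC(C)(C)C | intermediate (not isolated)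
12 | tert-butyl (2R,3S)-2-[2-(TBSO)propan-2-yl]-3-ethenyl-5-oxopyrrolidine-1-carboxylate | CC(C)(O[Si](C)(C)C(C)(C)C)[C@H]1[C@H](C=C)CC(=O)N1C(=O)OC(C)(C)C | intermediate
13 | tert-butyl N-[(3R,4S)-2-(TBSO)-4-ethenyl-2-methyl-6-oxoheptan-3-yl]carbamate | CC(C)(O[Si](C)(C)C(C)(C)C)[C@H](NC(=O)OC(C)(C)C)[C@H](C=C)CC(C)=O | intermediate
14 | (2R,3S)-2-[2-(TBSO)propan-2-yl]-3-ethenyl-5-methyl-3,4-dihydro-2H-pyrrole | CC(C)(O[Si](C)(C)C(C)(C)C)[C@H]1[C@H](C=C)CC(C)=N1 | intermediate
15 | methyllithium | [Li]C | starting material
16 | (2R,3S)-2-[2-(TBSO)propan-2-yl]-3-ethenyl-5,5-dimethylpyrrolidine | CC(C)(O[Si](C)(C)C(C)(C)C)[C@H]1[C@H](C=C)CC(C)(C)N1 | intermediate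
17 | 1,1-diazene of 16 (N1 doubly bonded to a terminal nitrogen) | CC(C)(O[Si](C)(C)C(C)(C)C)[C@H]1[C@H](C=C)CC(C)(C)[N+]1=[N-] | intermediate (not isolated)
18 | tert-butyl({2-[(1S,2S)-2-ethenyl-4,4-dimethylcyclobutyl]propan-2-yl}oxy)dimethylsilane | CC(C)(O[Si](C)(C)C(C)(C)C)[C@H]1[C@H](C=C)CC1(C)C | intermediate
19 | (1R,2S)-2-[2-(TBSO)propan-2-yl]-3,3-dimethylcyclobutane-1-carbaldehyde | CC(C)(O[Si](C)(C)C(C)(C)C)[C@H]1[C@H](C=O)CC1(C)C | intermediate (not isolated)
20 | {(1R,2S)-2-[2-(TBSO)propan-2-yl]-3,3-dimethylcyclobutyl}methanol | CC(C)(O[Si](C)(C)C(C)(C)C)[C@H]1[C@H](CO)CC1(C)C | intermediate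
21 | 2-[(1S,2R)-2-(hydroxymethyl)-4,4-dimethylcyclobutyl]propan-2-ol | CC(C)(O)[C@H]1[C@H](CO)CC1(C)C | intermediate
22 | 2-[(1S,2R)-2-(iodomethyl)-4,4-dimethylcyclobutyl]propan-2-ol | CC(C)(O)[C@H]1[C@H](CI)CC1(C)C | intermediate
23 | (2R,3R)-3-(iodomethyl)-1,1-dimethyl-2-(prop-1-en-2-yl)cyclobutane | C=C(C)[C@H]1[C@H](CI)CC1(C)C | intermediate
24 | phloroglucinol (benzene-1,3,5-triol) | Oc1cc(O)cc(O)c1 | starting material
25 | 3-methylbut-2-enoic acid | CC(C)=CC(O)=O | starting material
26 | 5,7-dihydroxy-2,2-dimethylchroman-4-one | CC1(C)CC(=O)c2c(O)cc(O)cc2O1 | intermediate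
27 | 7-(TBSO)-5-hydroxy-2,2-dimethylchroman-4-one | CC1(C)CC(=O)c2c(O)cc(O[Si](C)(C)C(C)(C)C)cc2O1 | intermediate
28 | 7-(TBSO)-5-hydroxy-6-iodo-2,2-dimethylchroman-4-one | CC1(C)CC(=O)c2c(O)c(I)c(O[Si](C)(C)C(C)(C)C)cc2O1 | intermediate
29 | 5,7-dihydroxy-6-iodo-2,2-dimethylchroman-4-one | CC1(C)CC(=O)c2c(O)c(I)c(O)cc2O1 | intermediate
30 | (E)-hex-2-enal | CCC/C=C/C=O | starting material
31 | lactone (O7 to carboxyl) of (R)-3-(5,7-dihydroxy-6-iodo-2,2-dimethyl-4-oxochroman-8-yl)hexanoic acid | CCC[C@@H]1CC(=O)Oc2c(I)c(O)c3C(=O)CC(C)(C)Oc3c12 | intermediate
32 | {[trans-3,3-dimethyl-2-(prop-1-en-2-yl)cyclobutyl]methyl}lithium, configuration as in 23 | C=C(C)[C@H]1[C@H](C[Li])CC1(C)C | intermediate (not isolated)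
33 | {[trans-3,3-dimethyl-2-(prop-1-en-2-yl)cyclobutyl]methyl}zinc chloride, configuration as in 23 | C=C(C)[C@H]1[C@H](C[Zn]Cl)CC1(C)C | intermediate (not isolated)
34 | lactone (O7 to carboxyl) of (R)-3-[5,7-dihydroxy-2,2-dimethyl-6-{[(1S,2R)-3,3-dimethyl-2-(prop-1-en-2-yl)cyclobutyl]methyl}-4-oxochroman-8-yl]hexanoic acid | CCC[C@@H]1CC(=O)Oc2c(C[C@@H]4CC(C)(C)[C@H]4C(C)=C)c(O)c3C(=O)CC(C)(C)Oc3c12 | intermediate
35 | methyl (R)-3-[5,7-dihydroxy-2,2-dimethyl-6-{[(1S,2R)-3,3-dimethyl-2-(prop-1-en-2-yl)cyclobutyl]methyl}-4-oxochroman-8-yl]hexanoate | CCC[C@H](CC(=O)OC)c1c(O)c(C[C@@H]4CC(C)(C)[C@H]4C(C)=C)c(O)c2C(=O)CC(C)(C)Oc12 | intermediate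
36 | 3-methylbut-2-en-1-yl acetate (prenyl acetate) | CC(C)=CCOC(C)=O | starting material
37 | methyl ester of the target (6R, side chain R, cyclobutane 1S,2R) | C=C(C)[C@H]1[C@H](C[C@]2(CC=C(C)C)C(=O)C([C@H](CCC)CC(=O)OC)=C3OC(C)(C)CC(=O)C3=C2O)CC1(C)C | intermediate
38 | CNP0358381.1 | C=C(C)[C@H]1[C@H](C[C@]2(CC=C(C)C)C(=O)C([C@H](CCC)CC(=O)O)=C3OC(C)(C)CC(=O)C3=C2O)CC1(C)C | target

## Step count and least certain steps

Total step count: 23. Longest linear sequence: 18 (steps 1–14, then 20–23); steps 15–19 form the second branch.

Step 10 (key step). The most likely failure is fragmentation of the 1,4-biradical across C3–C4 instead of closure, because neither radical end is stabilised and both are hindered. In addition, amination of the hindered N1 may be slow enough for trivalent iodine to oxidise the amine or the vinyl group first. The fallback separates N–N bond formation from the oxidation and moves nitrogen loss to low temperature. It sets out from 16: nitrosation (t-BuONO, CH2Cl2) gives the N-nitrosopyrrolidine F1, LiAlH4 reduces it to the 1-aminopyrrolidine F2, and t-BuOCl/Et3N at −78 °C oxidises F2 to diazene 17, which is irradiated or allowed to warm in pentane. The route is rejoined at 18.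

Step 22. The most likely failure is poor facial selectivity at C6: the existing stereocentres are remote, and the catalyst must tell the chromanone flank from the ester flank of a crowded, fully substituted phenoxide. Slow ionisation of the trisubstituted allyl acetate is a second concern. The fallback alkylates without palladium: 35 is treated with prenyl bromide under phase-transfer conditions (cinchona-derived quaternary ammonium salt, CsOH·H2O, toluene, −40 °C), a known way to dearomatise acylphloroglucinols. Because the C6 epimers are diastereomers, the unwanted epimeric methyl ester F3 is removed by chromatography. The route is rejoined at 37.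

Step 19. The most likely failure is O-acylation of the electron-poor iodophenoxide without the carbon–carbon bond-forming step, together with modest face discrimination for an aliphatic enal. The fallback switches from acyl azolium to iminium activation. It sets out from 29 and 30: a diphenylprolinol trimethylsilyl ether with PhCO2H in toluene mediates Friedel–Crafts alkylation and hemiacetalisation to the lactol F4, which is oxidised with Ag2CO3 on Celite. The route is rejoined at 31.

Step 20. The most likely failure is protonolysis of the zinc reagent by the phenol and slow transmetalation at a carbon flanked by two oxygen substituents, which wastes the more valuable fragment; β-hydride elimination is a further risk. The fallback is a B-alkyl Suzuki–Miyaura coupling. It sets out from 23: alkyllithium 32 is trapped with 9-methoxy-9-borabicyclo[3.3.1]nonane to give the lithium borinate complex F5, which couples with 31 under PdCl2(dppf)/K3PO4 in DMF. The route is rejoined at 34.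

Step 14. The most likely failure is ionisation of the chlorosulfite to a cyclobutylcarbinyl cation with ring expansion; elimination toward the ring and chloride-for-iodide exchange are lesser risks. The fallback is a Chugaev elimination. It sets out from 22: NaH/CS2 and then MeI give the S-methyl xanthate F6, whose thermolysis in toluene (syn-elimination through a cyclic transition state, no cation) gives 23.

Step 17. The most likely failure is iodination at C8 or at both free positions, which would misplace the side chain. The fallback inverts the order so that regiochemistry is decided by separation before iodine is introduced. It sets out from 26 and 30: the annulation of step 19 on the unprotected chromanone gives the O7/C8-fused lactone F7 after chromatographic removal of the C6-annulated isomer. Iodination of F7, whose only free ring carbon is C6, returns to 31.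

## Further compounds

F1 | step 10 | (2R,3S)-2-[2-(TBSO)propan-2-yl]-3-ethenyl-5,5-dimethyl-1-nitrosopyrrolidine | CC(C)(O[Si](C)(C)C(C)(C)C)[C@H]1[C@H](C=C)CC(C)(C)N1N=O
F2 | step 10 | (2R,3S)-2-[2-(TBSO)propan-2-yl]-3-ethenyl-5,5-dimethylpyrrolidin-1-amine | CC(C)(O[Si](C)(C)C(C)(C)C)[C@H]1[C@H](C=C)CC(C)(C)N1N
F3 | step 22 | (6S) epimer of 37 | C=C(C)[C@H]1[C@H](C[C@@]2(CC=C(C)C)C(=O)C([C@H](CCC)CC(=O)OC)=C3OC(C)(C)CC(=O)C3=C2O)CC1(C)C
F4 | step 19 | lactol (cyclic hemiacetal with O7) of (R)-3-(5,7-dihydroxy-6-iodo-2,2-dimethyl-4-oxochroman-8-yl)hexanal | CCC[C@@H]1CC(O)Oc2c(I)c(O)c3C(=O)CC(C)(C)Oc3c12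
F5 | step 20 | lithium 9-methoxy-9-{[trans-3,3-dimethyl-2-(prop-1-en-2-yl)cyclobutyl]methyl}-9-borabicyclo[3.3.1]nonan-9-uide, configuration as in 23 | [Li+].CO[B-]1(C[C@@H]3CC(C)(C)[C@H]3C(C)=C)C2CCCC1CCC2
F6 | step 14 | O-{2-[(1S,2R)-2-(iodomethyl)-4,4-dimethylcyclobutyl]propan-2-yl} S-methyl carbonodithioate | CSC(=S)OC(C)(C)[C@H]1[C@H](CI)CC1(C)C
F7 | step 17 | lactone (O7 to carboxyl) of (R)-3-(5,7-dihydroxy-2,2-dimethyl-4-oxochroman-8-yl)hexanoic acid | CCC[C@@H]1CC(=O)Oc2cc(O)c3C(=O)CC(C)(C)Oc3c12
A1 | alternative 1 | enol lactone of the side-chain acid onto O7, fused to ring A across C7–C8, with C4a still CH2 | C=C(C)[C@H]1[C@H](C[C@]2(CC=C(C)C)C3=C([C@H](CCC)CC(=O)O3)C(=O)CC2=O)CC1(C)C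
A2 | alternative 1 | 2-{[(1S,2R)-3,3-dimethyl-2-(prop-1-en-2-yl)cyclobutyl]methyl}-2-(3-methylbut-2-en-1-yl)cyclohexane-1,3,5-trione | C=C(C)[C@H]1[C@H](CC2(CC=C(C)C)C(=O)CC(=O)CC2=O)CC1(C)C
A3 | alternative 2 | methyl (1R,2R)-3,3-dimethyl-2-(prop-1-en-2-yl)cyclobutane-1-carboxylate | C=C(C)[C@H]1[C@H](C(=O)OC)CC1(C)C
A4 | alternative 2 | (3R)-2-diazo-4,4-dimethyl-3-(prop-1-en-2-yl)cyclopentan-1-one | C=C(C)[C@H]1C(=[N+]=[N-])C(=O)CC1(C)C
A5 | alternative 3 | tert-butyl ester of 38 | C=C(C)[C@H]1[C@H](C[C@]2(CC=C(C)C)C(=O)C([C@H](CCC)CC(=O)OC(C)(C)C)=C3OC(C)(C)CC(=O)C3=C2O)CC1(C)C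
A6 | alternative 3 | acyclic precursor of A5: 1-tert-butyl 7-S-ethyl 7-thioheptanedioate carrying 3-propyl (R), 4-(2,2-dimethyl-4-oxo-3,4-dihydro-2H-pyran-6-yl), 5-oxo, and at C6 the prenyl and cyclobutylmethyl groups | C=C(C)[C@H]1[C@H](C[C@](C(=O)SCC)(CC=C(C)C)C(=O)C([C@H](CCC)CC(=O)OC(C)(C)C)C2=CC(=O)CC(C)(C)O2)CC1(C)C
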